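The cyclohexane is numbered C1 (quaternary carbon carrying the keto chain), C2 (the CH carrying the oxobutyl group), C3 (the C(CH3)2 carbon) and C4–C6 (the CH2 carbons). It is cut into C4–C6 and a C3–C2–C1 unit whose two quaternary carbons are written as 1,1-disubstituted olefins flanking the stereogenic C2–H. This 1,4-diene comes from (S)-limonene (C2 bought) by ring cleavage, α-methylenation and chromium-mediated addition of the side-chain iodide. One manganese/nickel hydroalkylation with 1-chloro-3-iodopropane then forms C3–C4 and C6–C1, turns both =CH2 groups into ring methyls and sets C1 from C2. Hydrolysis, oxidation and opening of (S)-glycidyl acetate finish the target.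

Key step: step 6

Remark: the carbinol carbon made in step 5 is carried as both epimers, because step 8 oxidizes it to the ketone.

Step 1
Reactants: 1 (S)-(−)-limonene
Product: 2 (3S)-6-oxo-3-(prop-1-en-2-yl)heptanal
Conditions: O3 (1.0 equiv), CH2Cl2–MeOH, −78 °C; then Me2S, −78 °C to rt
Reagents that add atoms: ozone, [O-][O+]=O
Why: Ozonolysis with reductive work-up should cleave the more electron-rich trisubstituted ring olefin first and leave the isopropenyl group and the stereocenter untouched.

Step 2
Reactants: 2 (3S)-6-oxo-3-(prop-1-en-2-yl)heptanal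
Product: 3 (3R)-2-methylidene-6-oxo-3-(prop-1-en-2-yl)heptanal
Conditions: dimethylmethyleneiminium iodide, Et3N, CH2Cl2, rt
Reagents that add atoms: dimethylmethyleneiminium iodide, C=[N+](C)C.[I-]
Why: A Mannich reaction at the aldehyde α-carbon followed by base-induced loss of dimethylamine (α-methylenation) should be faster for the aldehyde than for the methyl ketone, and the tertiary amine base should not epimerize the adjacent stereocenter.

Step 3
Reactants: 4 (3R)-5-methoxy-3-methyl-5-oxopentanoic acid
Product: 5 methyl (3R)-5-hydroxy-3-methylpentanoate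
Conditions: BH3·SMe2, THF, 0 °C to rt; then H2O
Reagents that add atoms: none
Why: Borane reduces a free carboxylic acid much faster than a methyl ester (chemoselective borane reduction), and the stereocenter is not involved.

Step 4
Reactants: 5 methyl (3R)-5-hydroxy-3-methylpentanoate
Product: 6 methyl (3S)-5-iodo-3-methylpentanoate
Conditions: I2, PPh3, imidazole, CH2Cl2, 0 °C
Reagents that add atoms: iodine, II
Why: An Appel-type iodination converts the primary alcohol into the iodide under neutral conditions before it can lactonize.

Step 5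
Reactants: 6 methyl (3S)-5-iodo-3-methylpentanoate; 3 (3R)-2-methylidene-6-oxo-3-(prop-1-en-2-yl)heptanal
Product: 8 methyl (3R,8R)-6-hydroxy-3-methyl-7-methylidene-11-oxo-8-(prop-1-en-2-yl)dodecanoate (both C6 epimers), via alkylchromium dichloride 7 (not isolated)
Conditions: CrCl2 (4 equiv), cobalt phthalocyanine Co(C32H16N8) (cat.), DMF, rt; then H2O
Reagents that add atoms: none
Why: The cobalt-catalysed formation of an alkylchromium reagent and its Nozaki–Hiyama–Kishi-type addition should select the aldehyde over the methyl ketone and the ester and add 1,2 to the enal; the new carbinol center is not controlled and is removed in step 8.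

Step 6
Reactants: 8 methyl (3R,8R)-6-hydroxy-3-methyl-7-methylidene-11-oxo-8-(prop-1-en-2-yl)dodecanoate (both C6 epimers); 9 1-chloro-3-iodopropane
Product: 11 methyl (3R)-6-hydroxy-3-methyl-6-[(1R,2R)-1,3,3-trimethyl-2-(3-oxobutyl)cyclohexyl]hexanoate (both C6 epimers), via chloropropyl diene 10 (not isolated)
Conditions: 9 (slow addition), Mn(dpm)3 (cat.), Ni(acac)2 (cat.), PhSiH3, K2CO3, NaI (cat.), (CF3)2CHOH, ClCH2CH2Cl–propylene carbonate, rt, high dilution
Reagents that add atoms: none
Why: Proposed new method: a manganese hydride made from Mn(dpm)3 and PhSiH3 transfers a hydrogen atom to the CH2 end of the isopropenyl group, the tertiary radical is captured by the 3-chloropropylnickel species formed from the C–I bond of 9, and reductive elimination forms the C3–C4 bond and gives 10; after chloride–iodide exchange the pendant halide enters nickel in the same way, a second hydrogen atom transfer to the methylidene group gives the tertiary radical at C1, and its intramolecular capture and reductive elimination form the C6–C1 bond. The closest known reaction type is the intermolecular manganese/nickel Markovnikov hydroalkylation of 1,1-disubstituted olefins with primary alkyl iodides to give quaternary carbons; new is its double use on one 1,4-diene with a 1,3-dihalide so that a ring closes. The six-membered ring closes by alkyl–alkyl reductive elimination from a seven-membered nickelacycle, formally the union of a tertiary radical with a primary halide six atoms away, and not by free-radical addition to an olefin. The new quaternary stereocenter C1 is set in this ring closure by the existing C2: in the chair-like arrangement the oxobutyl chain on C2 is equatorial and the bulkier hydroxyalkyl group on C1 takes the equatorial site, away from the axial methyl on C3, so the new methyl becomes axial and trans to H-2. The step needs Markovnikov regiochemistry at both olefins (secured by hydrogen atom transfer, which gives tertiary radicals), a first intermolecular coupling at the less hindered isopropenyl group through C–I and not C–Cl (secured by sterics and by the halide difference), and ring closure faster than a second intermolecular coupling (secured by dilution and slow addition).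

Step 7
Reactants: 11 methyl (3R)-6-hydroxy-3-methyl-6-[(1R,2R)-1,3,3-trimethyl-2-(3-oxobutyl)cyclohexyl]hexanoate (both C6 epimers)
Product: 12 (3R)-6-hydroxy-3-methyl-6-[(1R,2R)-1,3,3-trimethyl-2-(3-oxobutyl)cyclohexyl]hexanoic acid (both C6 epimers)
Conditions: LiOH, THF–MeOH–H2O, 0 °C to rt; then dilute HCl
Reagents that add atoms: lithium hydroxide, [Li+].[OH-]
Why: Saponification at the hydroxy ketone stage, before the 1,6-diketone exists, should avoid base-induced aldol cyclization.

Step 8
Reactants: 12 (3R)-6-hydroxy-3-methyl-6-[(1R,2R)-1,3,3-trimethyl-2-(3-oxobutyl)cyclohexyl]hexanoic acid (both C6 epimers)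
Product: 13 (3R)-3-methyl-6-oxo-6-[(1R,2R)-1,3,3-trimethyl-2-(3-oxobutyl)cyclohexyl]hexanoic acid
Conditions: Dess–Martin periodinane, CH2Cl2, rt
Reagents that add atoms: none
Why: Dess–Martin oxidation converts the hindered secondary carbinol into the ketone under neutral conditions that leave the acid, the methyl ketone and the non-enolizable quaternary center untouched.

Step 9
Reactants: 14 (R)-glycidol
Product: 15 (S)-glycidyl acetate
Conditions: Ac2O, Et3N, DMAP (cat.), CH2Cl2, 0 °C
Reagents that add atoms: acetic anhydride, CC(=O)OC(C)=O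
Why: O-Acetylation of the primary alcohol under mild base leaves the epoxide and its stereocenter intact; the descriptor changes from R to S only through the priority rules.

Step 10
Reactants: 13 (3R)-3-methyl-6-oxo-6-[(1R,2R)-1,3,3-trimethyl-2-(3-oxobutyl)cyclohexyl]hexanoic acid; 15 (S)-glycidyl acetate
Product: 16 (2R)-3-acetoxy-2-hydroxypropyl (3R)-3-methyl-6-oxo-6-[(1R,2R)-1,3,3-trimethyl-2-(3-oxobutyl)cyclohexyl]hexanoate (target)
Conditions: n-Bu4NBr (cat.), toluene, 90 °C
Reagents that add atoms: none
Why: Halide-catalysed SN2 opening of the terminal epoxide by the carboxylic acid at the unsubstituted carbon should free the secondary alcohol directly with the configuration bought in 14, without a base strong enough to drive acyl migration.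

Compound list
1 | (S)-(−)-limonene, (4S)-1-methyl-4-(prop-1-en-2-yl)cyclohex-1-ene | CC1=CC[C@H](CC1)C(C)=C | starting material
2 | (3S)-6-oxo-3-(prop-1-en-2-yl)heptanal | CC(=O)CC[C@@H](CC=O)C(C)=C | intermediate
3 | (3R)-2-methylidene-6-oxo-3-(prop-1-en-2-yl)heptanal | CC(=O)CC[C@@H](C(=C)C=O)C(C)=C | intermediate
4 | (3R)-5-methoxy-3-methyl-5-oxopentanoic acid (monomethyl (R)-3-methylglutarate) | OC(=O)C[C@@H](C)CC(=O)OC | starting material
5 | methyl (3R)-5-hydroxy-3-methylpentanoate | OCC[C@@H](C)CC(=O)OC | intermediate
6 | methyl (3S)-5-iodo-3-methylpentanoate | ICC[C@@H](C)CC(=O)OC | intermediate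
7 | [(3S)-5-methoxy-3-methyl-5-oxopentyl]chromium dichloride | Cl[Cr](Cl)CC[C@@H](C)CC(=O)OC | intermediate (not isolated)
8 | methyl (3R,8R)-6-hydroxy-3-methyl-7-methylidene-11-oxo-8-(prop-1-en-2-yl)dodecanoate (both C6 epimers) | CC(=O)CC[C@@H](C(=C)C(O)CC[C@@H](C)CC(=O)OC)C(C)=C | intermediate
9 | 1-chloro-3-iodopropane | ClCCCI | starting material
10 | methyl (3R,8R)-8-(5-chloro-2-methylpentan-2-yl)-6-hydroxy-3-methyl-7-methylidene-11-oxododecanoate (both C6 epimers) | CC(=O)CC[C@@H](C(=C)C(O)CC[C@@H](C)CC(=O)OC)C(C)(C)CCCCl | intermediate (not isolated)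
11 | methyl (3R)-6-hydroxy-3-methyl-6-[(1R,2R)-1,3,3-trimethyl-2-(3-oxobutyl)cyclohexyl]hexanoate (both C6 epimers) | CC(=O)CC[C@@H]1C(C)(C)CCC[C@@]1(C)C(O)CC[C@@H](C)CC(=O)OC | intermediate
12 | (3R)-6-hydroxy-3-methyl-6-[(1R,2R)-1,3,3-trimethyl-2-(3-oxobutyl)cyclohexyl]hexanoic acid (both C6 epimers) | CC(=O)CC[C@@H]1C(C)(C)CCC[C@@]1(C)C(O)CC[C@@H](C)CC(=O)O | intermediate
13 | (3R)-3-methyl-6-oxo-6-[(1R,2R)-1,3,3-trimethyl-2-(3-oxobutyl)cyclohexyl]hexanoic acid | CC(=O)CC[C@@H]1C(C)(C)CCC[C@@]1(C)C(=O)CC[C@@H](C)CC(=O)O | intermediate
14 | (R)-glycidol, [(2R)-oxiran-2-yl]methanol | OC[C@@H]1CO1 | starting material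
15 | (S)-glycidyl acetate, [(2S)-oxiran-2-yl]methyl acetate | CC(=O)OC[C@@H]1CO1 | intermediate
16 | (2R)-3-acetoxy-2-hydroxypropyl (3R)-3-methyl-6-oxo-6-[(1R,2R)-1,3,3-trimethyl-2-(3-oxobutyl)cyclohexyl]hexanoate | CC(=O)CC[C@@H]1C(C)(C)CCC[C@@]1(C)C(=O)CC[C@@H](C)CC(=O)OC[C@H](O)COC(C)=O | target

Total step count: 10. Longest linear sequence: 7 steps (1, 2, 5, 6, 7, 8, 10; the branch 3, 4, 5, 6, 7, 8, 10 is equally long).

Steps most likely to fail

Step 6 (proposed new method). Ring closure may lose to a second intermolecular coupling or to reduction of the carbon–halogen bond. The primary radical released on nickel activation may add to the olefin terminus and close a seven-membered ring. A first coupling at the methylidene group instead of the isopropenyl group would set the quaternary center without ring control and erode the selectivity. The fallback runs from 8 to 13 in known reaction types. Dess–Martin oxidation of 8 gives methyl (3R,8R)-3-methyl-7-methylidene-6,11-dioxo-8-(prop-1-en-2-yl)dodecanoate F1. Conjugate reduction of the α-methylidene ketone with [(Ph3P)CuH]6 gives methyl (3R,8S)-3,7-dimethyl-6,11-dioxo-8-(prop-1-en-2-yl)dodecanoate F2 (both C7 epimers). The intermolecular Mn(dpm)3/Ni(acac)2/PhSiH3 hydroalkylation of the one remaining olefin with 9 gives methyl (3R,8S)-8-(5-chloro-2-methylpentan-2-yl)-3,7-dimethyl-6,11-dioxododecanoate F3. LiOH gives (3R,8S)-8-(5-chloro-2-methylpentan-2-yl)-3,7-dimethyl-6,11-dioxododecanoic acid F4. NaI (cat.) and KOt-Bu in THF then close the ring by intramolecular C-alkylation of the more substituted ketone enolate through the same chair; aldol additions are reversible here and the carboxylate cannot be acylated. Acidification gives 13.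

Step 10. Attack at the internal epoxide carbon, or migration of an acyl group onto the new secondary hydroxyl at the reaction temperature, would scramble the glyceride. The fallback runs from 13 to 16 and builds the glycerol unit from a protected diol instead of an epoxide. Steglich esterification of 13 with (S)-solketal (EDC·HCl, DMAP, CH2Cl2) gives [(4R)-2,2-dimethyl-1,3-dioxolan-4-yl]methyl (3R)-3-methyl-6-oxo-6-[(1R,2R)-1,3,3-trimethyl-2-(3-oxobutyl)cyclohexyl]hexanoate F5. Acetonide cleavage with an acidic resin in methanol at 0 °C gives (2R)-2,3-dihydroxypropyl (3R)-3-methyl-6-oxo-6-[(1R,2R)-1,3,3-trimethyl-2-(3-oxobutyl)cyclohexyl]hexanoate F6. Acetylation of the primary hydroxyl alone (AcCl, 2,4,6-collidine, CH2Cl2, −78 °C) gives 16.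

Step 1. Ozone may also attack the isopropenyl group before the ring olefin is consumed, which lowers the amount of 2 and complicates its purification. The fallback runs from 1 to 2 and replaces ozonolysis by epoxidation and glycol cleavage. mCPBA in CH2Cl2 at 0 °C epoxidizes the trisubstituted ring olefin and gives (4S)-limonene 1,2-oxide F7 (both epoxide diastereomers). Periodic acid in aqueous THF hydrolyses the epoxide and cleaves the diol to 2.

Further compounds
F1 | step 6 | methyl (3R,8R)-3-methyl-7-methylidene-6,11-dioxo-8-(prop-1-en-2-yl)dodecanoate | CC(=O)CC[C@@H](C(=C)C(=O)CC[C@@H](C)CC(=O)OC)C(C)=C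
F2 | step 6 | methyl (3R,8S)-3,7-dimethyl-6,11-dioxo-8-(prop-1-en-2-yl)dodecanoate (both C7 epimers) | CC(=O)CC[C@@H](C(C)C(=O)CC[C@@H](C)CC(=O)OC)C(C)=C
F3 | step 6 | methyl (3R,8S)-8-(5-chloro-2-methylpentan-2-yl)-3,7-dimethyl-6,11-dioxododecanoate (both C7 epimers) | CC(=O)CC[C@@H](C(C)C(=O)CC[C@@H](C)CC(=O)OC)C(C)(C)CCCCl
F4 | step 6 | (3R,8S)-8-(5-chloro-2-methylpentan-2-yl)-3,7-dimethyl-6,11-dioxododecanoic acid (both C7 epimers) | CC(=O)CC[C@@H](C(C)C(=O)CC[C@@H](C)CC(=O)O)C(C)(C)CCCCl
F5 | step 10 | [(4R)-2,2-dimethyl-1,3-dioxolan-4-yl]methyl (3R)-3-methyl-6-oxo-6-[(1R,2R)-1,3,3-trimethyl-2-(3-oxobutyl)cyclohexyl]hexanoate | CC(=O)CC[C@@H]1C(C)(C)CCC[C@@]1(C)C(=O)CC[C@@H](C)CC(=O)OC[C@H]2COC(C)(C)O2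
F6 | step 10 | (2R)-2,3-dihydroxypropyl (3R)-3-methyl-6-oxo-6-[(1R,2R)-1,3,3-trimethyl-2-(3-oxobutyl)cyclohexyl]hexanoate | CC(=O)CC[C@@H]1C(C)(C)CCC[C@@]1(C)C(=O)CC[C@@H](C)CC(=O)OC[C@H](O)CO
F7 | step 1 | (4S)-limonene 1,2-oxide (both epoxide diastereomers) | CC12OC1C[C@H](CC2)C(C)=C
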